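**Retrosynthetic overview**
1. The C1 hydroperoxide and the 10(14)-methylidene come last, from a singlet-oxygen ene reaction on the 1(10)-E alkene of diol ester 31.
2. 31 comes from hydroxy lactone 23 by acylation of the C8 hydroxyl with acetonide acid 29, then acetonide removal.
3. Key step: 23 comes from acyclic enal/(Z)-2-(bromomethyl)enoate 20 by an indium Barbier closure. C7 (the β-carbon of the enoate, made nucleophilic as an allylindium) attacks the C6 aldehyde. This closes the ten-membered carbocycle first and sets C6 and C7; the cis γ-lactone then forms on it in the same operation.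
4. 20 comes from aldehyde 16 (Morita–Baylis–Hillman reaction, SN2' bromination, acetal hydrolysis). 16 comes from a B-alkyl Suzuki union (C3–C4) of diene 7 with (Z)-iodoalkene 13.
5. 7 comes from (R)-glycidol (C8 stereocentre), acetylide and carboalumination; 13 from propiolaldehyde diethyl acetal; 29 from a (R)-malic-acid-derived ester.

Assumption: the SMILES is taken literally, i.e. cis-fused lactone (6S,7R,8S), 1R, side chain 3R, and CH2OAc trans to C6 on the C4=C5 bond; germacrane locants (C1–C15) are used in the explanations.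

**Step 1**
Reactants: 1 (R)-glycidol; 2 lithium acetylide ethylenediamine complex
Product: 3 (2S)-pent-4-yne-1,2-diol
Conditions: LiC≡CH·H2NCH2CH2NH2 (2.5 equiv), DMSO, 0 °C → rt; then H2O
Reagents that add atoms: none
Why: SN2 epoxide opening by the acetylide at the terminal CH2 breaks no bond at the stereocentre (Payne equilibration converges on the same diol), so C8 comes unchanged from the chiral pool.

**Step 2**
Reactants: 3 (2S)-pent-4-yne-1,2-diol
Product: 4 (2S)-1,2-bis(triethylsilyloxy)pent-4-yne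
Conditions: TESCl (2.3 equiv), imidazole, CH2Cl2, 0 °C → rt
Reagents that add atoms: triethylsilyl chloride, CC[Si](Cl)(CC)CC
Why: Bis-silylation masks both hydroxyls; the primary silyl ether is the latent C7 aldehyde and the secondary one is the bulky C8 group that later steers the ring closure.

**Step 3**
Reactants: 4 (2S)-1,2-bis(triethylsilyloxy)pent-4-yne; 5 vinyl bromide
Product: 7 (3E,6S)-4-methyl-6,7-bis(triethylsilyloxy)hepta-1,3-diene, via alkenyldimethylalane 6 (not isolated)
Conditions: Me3Al, Cp2ZrCl2 (cat.), CH2Cl2, 0 °C → rt; then CH2=CHBr, Pd(PPh3)4 (cat.), ZnCl2 (0.3 equiv), THF, rt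
Reagents that add atoms: trimethylaluminium, C[Al](C)C
Why: Negishi zirconium-catalysed syn-carboalumination (methyl to the internal carbon, aluminium terminal) fixes the 1(10)-E trisubstituted alkene, and the Pd/Zn-catalysed Negishi coupling of the alkenylalane with vinyl bromide proceeds with retention.

**Step 4**
Reactants: 8 3,3-diethoxyprop-1-yne
Product: 10 4,4-diethoxybut-2-yn-1-ol, via lithium acetylide 9 (not isolated)
Conditions: n-BuLi, THF, −78 °C; then (CH2O)n, → rt; then H2O
Reagents that add atoms: paraformaldehyde (formaldehyde), C=O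
Why: Acetylide addition to formaldehyde (hydroxymethylation) installs C15 and the hydroxyl that directs the next step.

**Step 5**
Reactants: 10 4,4-diethoxybut-2-yn-1-ol
Product: 12 (2Z)-4,4-diethoxy-2-iodobut-2-en-1-ol, via vinylstannane 11 (not isolated)
Conditions: Bu3SnH, [Cp*RuCl]4 (cat.), CH2Cl2, rt; then I2, 0 °C
Reagents that add atoms: iodine, II
Why: Hydroxyl-directed ruthenium-catalysed trans-hydrostannation puts tin on the carbon next to CH2OH and hydrogen anti to it, and iododestannylation with retention leaves iodine cis to the acetal carbon (so later C3 is cis to C6 and CH2OAc trans to C6).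

**Step 6**
Reactants: 12 (2Z)-4,4-diethoxy-2-iodobut-2-en-1-ol
Product: 13 (2Z)-4,4-diethoxy-2-iodobut-2-en-1-yl acetate
Conditions: Ac2O, pyridine, DMAP (cat.), CH2Cl2, 0 °C
Reagents that add atoms: acetic anhydride, CC(=O)OC(C)=O
Why: Standard DMAP-catalysed acetylation installs the C15 acetate, which no later step cleaves.

**Step 7**
Reactants: 7 (3E,6S)-4-methyl-6,7-bis(triethylsilyloxy)hepta-1,3-diene; 13 (2Z)-4,4-diethoxy-2-iodobut-2-en-1-yl acetate
Product: 15 (2E,5E,8S)-2-(2,2-diethoxyethylidene)-6-methyl-8,9-bis(triethylsilyloxy)non-5-en-1-yl acetate, via alkylborane 14 (not isolated)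
Conditions: 9-BBN, THF, 0 °C → rt; then 13, PdCl2(dppf) (cat.), AsPh3, K3PO4 (aq), DMF, rt
Reagents that add atoms: none
Why: 9-BBN hydroborates only the terminal vinyl group of the diene (boron on the end carbon), and the B-alkyl Suzuki–Miyaura coupling forms C3–C4 with retention of the iodoalkene geometry.

**Step 8**
Reactants: 15 (2E,5E,8S)-2-(2,2-diethoxyethylidene)-6-methyl-8,9-bis(triethylsilyloxy)non-5-en-1-yl acetate
Product: 16 (2S,4E,8E)-8-(acetoxymethyl)-10,10-diethoxy-4-methyl-2-(triethylsilyloxy)deca-4,8-dienal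
Conditions: (COCl)2, DMSO, CH2Cl2, −78 → −40 °C; then Et3N, → 0 °C
Reagents that add atoms: none
Why: Under Swern conditions the primary triethylsilyl ether is cleaved and oxidised directly to the aldehyde, while the secondary silyl ether, acetal and acetate are untouched.

**Step 9**
Reactants: 16 (2S,4E,8E)-8-(acetoxymethyl)-10,10-diethoxy-4-methyl-2-(triethylsilyloxy)deca-4,8-dienal; 17 methyl acrylate
Product: 18 methyl (4S,6E,10E)-10-(acetoxymethyl)-12,12-diethoxy-3-hydroxy-6-methyl-2-methylidene-4-(triethylsilyloxy)dodeca-6,10-dienoate (both C3 epimers)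
Conditions: methyl acrylate (excess), DABCO, neat, rt, 4–6 d
Reagents that add atoms: none
Why: Morita–Baylis–Hillman reaction of the activated α-silyloxy aldehyde adds C11–C13; the new carbinol centre is irrelevant because it becomes sp2 in the next step, and the C6 aldehyde stays masked as the acetal.

**Step 10**
Reactants: 18 methyl (4S,6E,10E)-10-(acetoxymethyl)-12,12-diethoxy-3-hydroxy-6-methyl-2-methylidene-4-(triethylsilyloxy)dodeca-6,10-dienoate
Product: 19 methyl (2Z,4S,6E,10E)-10-(acetoxymethyl)-2-(bromomethyl)-12,12-diethoxy-6-methyl-4-(triethylsilyloxy)dodeca-2,6,10-trienoate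
Conditions: NBS, Me2S (premixed), CH2Cl2, 0 °C → rt
Reagents that add atoms: N-bromosuccinimide, O=C1CCC(=O)N1Br
Why: Corey–Kim-type activation followed by SN2' attack of bromide gives the rearranged allylic bromide as the favoured Z isomer (CH2Br cis to C8, ester trans), the geometry needed for a syn allylation.

**Step 11**
Reactants: 19 methyl (2Z,4S,6E,10E)-10-(acetoxymethyl)-2-(bromomethyl)-12,12-diethoxy-6-methyl-4-(triethylsilyloxy)dodeca-2,6,10-trienoate
Product: 20 methyl (2Z,4S,6E,10E)-10-(acetoxymethyl)-2-(bromomethyl)-6-methyl-12-oxo-4-(triethylsilyloxy)dodeca-2,6,10-trienoate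
Conditions: oxalic acid, wet SiO2, CH2Cl2, rt
Reagents that add atoms: water, O
Why: The very labile allylic acetal hydrolyses under mild heterogeneous acid to the enal without touching the secondary silyl ether or isomerising the C4=C5 bond; the enal is used at once.

**Step 12**
Reactants: 20 methyl (2Z,4S,6E,10E)-10-(acetoxymethyl)-2-(bromomethyl)-6-methyl-12-oxo-4-(triethylsilyloxy)dodeca-2,6,10-trienoate
Product: 23 [(3aR,4S,6E,10E,11aS)-4-hydroxy-6-methyl-3-methylidene-2-oxo-2,3,3a,4,5,8,9,11a-octahydrocyclodeca[b]furan-10-yl]methyl acetate, via hydroxy ester 21 (not isolated), via silyl lactone 22 (not isolated)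
Conditions: In powder, THF/H2O (3:1), 2 mM, 35 °C; then PPTS, MeOH, rt
Reagents that add atoms: none
Why: Intramolecular indium Barbier allylation in which the transient 2-(methoxycarbonyl)allylindium makes C7, normally the electrophilic β-carbon of the enoate, a homoenolate-type nucleophile that adds 1,2 to the C6 aldehyde through a closed chair, where the Z geometry (CH2In cis to C8) gives the syn adduct and hence the cis lactone, and the C8 centre selects the face (C8–H eclipsing the alkene to avoid allylic 1,3-strain, the bulky silyloxy group anti to the incoming aldehyde, tether carbon C9 gauche) to give 6S,7S, after which PPTS/MeOH lactonises and removes the silyl group.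

**Step 13**
Reactants: 24 methyl 2-[(4R)-2,2-dimethyl-1,3-dioxolan-4-yl]acetate
Product: 28 methyl 2-[(4R)-2,2-dimethyl-1,3-dioxolan-4-yl]prop-2-enoate, via lithium enolate 25 (not isolated), via Mannich base 26 (not isolated), via ammonium iodide 27 (not isolated)
Conditions: LDA, THF, −78 °C; then CH2=NMe2+ I−, → 0 °C; then MeI, MeOH, rt; then NaHCO3 (aq), CH2Cl2, rt
Reagents that add atoms: Eschenmoser's salt (N,N-dimethylmethyleneiminium iodide), C=[N+](C)C.[I-]
Why: Mannich α-methylenation (enolate aminomethylation, quaternisation, mild-base β-elimination) at −78 °C avoids β-alkoxide loss and leaves the dioxolane stereocentre untouched.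

**Step 14**
Reactants: 28 methyl 2-[(4R)-2,2-dimethyl-1,3-dioxolan-4-yl]prop-2-enoate
Product: 29 2-[(4R)-2,2-dimethyl-1,3-dioxolan-4-yl]prop-2-enoic acid
Conditions: LiOH, THF/H2O, 0 °C; then HCl (aq) to pH 4, 0 °C
Reagents that add atoms: lithium hydroxide, [Li+].[OH-]
Why: Cold saponification of the methyl ester followed by careful acidification gives the acid with the acetonide intact.

**Step 15**
Reactants: 23 [(3aR,4S,6E,10E,11aS)-4-hydroxy-6-methyl-3-methylidene-2-oxo-2,3,3a,4,5,8,9,11a-octahydrocyclodeca[b]furan-10-yl]methyl acetate; 29 2-[(4R)-2,2-dimethyl-1,3-dioxolan-4-yl]prop-2-enoic acid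
Product: 30 (3aR,4S,6E,10E,11aS)-10-(acetoxymethyl)-6-methyl-3-methylidene-2-oxo-2,3,3a,4,5,8,9,11a-octahydrocyclodeca[b]furan-4-yl 2-[(4R)-2,2-dimethyl-1,3-dioxolan-4-yl]prop-2-enoate
Conditions: DCC, DMAP (cat.), CH2Cl2, 0 °C → rt
Reagents that add atoms: none
Why: Steglich esterification acylates the C8 hydroxyl with retention of configuration, as in known acylations of 8-hydroxy germacranolides.

**Step 16**
Reactants: 30 (3aR,4S,6E,10E,11aS)-10-(acetoxymethyl)-6-methyl-3-methylidene-2-oxo-2,3,3a,4,5,8,9,11a-octahydrocyclodeca[b]furan-4-yl 2-[(4R)-2,2-dimethyl-1,3-dioxolan-4-yl]prop-2-enoate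
Product: 31 (3aR,4S,6E,10E,11aS)-10-(acetoxymethyl)-6-methyl-3-methylidene-2-oxo-2,3,3a,4,5,8,9,11a-octahydrocyclodeca[b]furan-4-yl (3R)-3,4-dihydroxy-2-methylidenebutanoate
Conditions: AcOH/H2O/THF (3:1:1), rt
Reagents that add atoms: none
Why: Mild aqueous-acid hydrolysis of the terminal acetonide frees the side-chain diol without touching the acetate, the lactone or the stereocentres.

**Step 17**
Reactants: 31 (3aR,4S,6E,10E,11aS)-10-(acetoxymethyl)-6-methyl-3-methylidene-2-oxo-2,3,3a,4,5,8,9,11a-octahydrocyclodeca[b]furan-4-yl (3R)-3,4-dihydroxy-2-methylidenebutanoate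
Product: 32 (3aR,4S,7R,10E,11aS)-10-(acetoxymethyl)-7-hydroperoxy-3,6-dimethylidene-2-oxo-2,3,3a,4,5,6,7,8,9,11a-decahydrocyclodeca[b]furan-4-yl (3R)-3,4-dihydroxy-2-methylidenebutanoate
Conditions: O2, tetraphenylporphyrin (cat.), visible light, CH2Cl2, −20 °C
Reagents that add atoms: oxygen, O=O
Why: Schenck ene reaction of singlet oxygen at the only electron-rich alkene (the other three are deactivated) takes a hydrogen from the C14 methyl on the disubstituted side (cis effect) and delivers oxygen to C1 from the outer face of the ring, which by analogy with the 1β-hydroperoxides formed from 1(10)-E germacranolides with the same C7/C8 configuration should give 1R.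

**Compound list**
1 | (R)-glycidol | OC[C@@H]1CO1 | starting material
2 | lithium acetylide ethylenediamine complex | [Li+].[C-]#C.NCCN | starting material
3 | (2S)-pent-4-yne-1,2-diol | C#CC[C@H](O)CO | intermediate
4 | (2S)-1,2-bis(triethylsilyloxy)pent-4-yne | C#CC[C@H](O[Si](CC)(CC)CC)CO[Si](CC)(CC)CC | intermediate
5 | vinyl bromide | C=CBr | starting material
6 | dimethyl[(1E,4S)-2-methyl-4,5-bis(triethylsilyloxy)pent-1-enyl]alane | C[Al](C)/C=C(\C)C[C@H](O[Si](CC)(CC)CC)CO[Si](CC)(CC)CC | intermediate (not isolated)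
7 | (3E,6S)-4-methyl-6,7-bis(triethylsilyloxy)hepta-1,3-diene | C=C/C=C(\C)C[C@H](O[Si](CC)(CC)CC)CO[Si](CC)(CC)CC | intermediate
8 | 3,3-diethoxyprop-1-yne | C#CC(OCC)OCC | starting material
9 | lithium 3,3-diethoxyprop-1-yn-1-ide | [Li+].[C-]#CC(OCC)OCC | intermediate (not isolated)
10 | 4,4-diethoxybut-2-yn-1-ol | OCC#CC(OCC)OCC | intermediate
11 | (2Z)-4,4-diethoxy-2-(tributylstannyl)but-2-en-1-ol | OC/C(=C/C(OCC)OCC)[Sn](CCCC)(CCCC)CCCC | intermediate (not isolated)
12 | (2Z)-4,4-diethoxy-2-iodobut-2-en-1-ol | OC/C(I)=C/C(OCC)OCC | intermediate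
13 | (2Z)-4,4-diethoxy-2-iodobut-2-en-1-yl acetate | CC(=O)OC/C(I)=C/C(OCC)OCC | intermediate
14 | 9-[(3E,6S)-4-methyl-6,7-bis(triethylsilyloxy)hept-3-enyl]-9-borabicyclo[3.3.1]nonane | B1(CC/C=C(\C)C[C@H](O[Si](CC)(CC)CC)CO[Si](CC)(CC)CC)C2CCCC1CCC2 | intermediate (not isolated)
15 | (2E,5E,8S)-2-(2,2-diethoxyethylidene)-6-methyl-8,9-bis(triethylsilyloxy)non-5-en-1-yl acetate | CCOC(OCC)/C=C(/COC(C)=O)CC/C=C(\C)C[C@H](O[Si](CC)(CC)CC)CO[Si](CC)(CC)CC | intermediate
16 | (2S,4E,8E)-8-(acetoxymethyl)-10,10-diethoxy-4-methyl-2-(triethylsilyloxy)deca-4,8-dienal | CCOC(OCC)/C=C(/COC(C)=O)CC/C=C(\C)C[C@H](O[Si](CC)(CC)CC)C=O | intermediate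
17 | methyl acrylate | C=CC(=O)OC | starting material
18 | methyl (4S,6E,10E)-10-(acetoxymethyl)-12,12-diethoxy-3-hydroxy-6-methyl-2-methylidene-4-(triethylsilyloxy)dodeca-6,10-dienoate (both C3 epimers) | CCOC(OCC)/C=C(/COC(C)=O)CC/C=C(\C)C[C@H](O[Si](CC)(CC)CC)C(O)C(=C)C(=O)OC | intermediate
19 | methyl (2Z,4S,6E,10E)-10-(acetoxymethyl)-2-(bromomethyl)-12,12-diethoxy-6-methyl-4-(triethylsilyloxy)dodeca-2,6,10-trienoate | CCOC(OCC)/C=C(/COC(C)=O)CC/C=C(\C)C[C@H](O[Si](CC)(CC)CC)/C=C(\CBr)C(=O)OC | intermediate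
20 | methyl (2Z,4S,6E,10E)-10-(acetoxymethyl)-2-(bromomethyl)-6-methyl-12-oxo-4-(triethylsilyloxy)dodeca-2,6,10-trienoate | O=C/C=C(/COC(C)=O)CC/C=C(\C)C[C@H](O[Si](CC)(CC)CC)/C=C(\CBr)C(=O)OC | intermediate
21 | methyl 2-[(1S,2S,3E,7E,10S)-4-(acetoxymethyl)-2-hydroxy-8-methyl-10-(triethylsilyloxy)cyclodeca-3,7-dien-1-yl]prop-2-enoate | COC(=O)C(=C)[C@H]1[C@@H](O)/C=C(/COC(C)=O)CC/C=C(\C)C[C@@H]1O[Si](CC)(CC)CC | intermediate (not isolated)
22 | [(3aS,4S,6E,10E,11aS)-6-methyl-3-methylidene-2-oxo-4-(triethylsilyloxy)-2,3,3a,4,5,8,9,11a-octahydrocyclodeca[b]furan-10-yl]methyl acetate | C=C1C(=O)O[C@H]2/C=C(/COC(C)=O)CC/C=C(\C)C[C@H](O[Si](CC)(CC)CC)[C@@H]12 | intermediate (not isolated)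
23 | [(3aR,4S,6E,10E,11aS)-4-hydroxy-6-methyl-3-methylidene-2-oxo-2,3,3a,4,5,8,9,11a-octahydrocyclodeca[b]furan-10-yl]methyl acetate | C=C1C(=O)O[C@H]2/C=C(/COC(C)=O)CC/C=C(\C)C[C@H](O)[C@@H]12 | intermediate
24 | methyl 2-[(4R)-2,2-dimethyl-1,3-dioxolan-4-yl]acetate | COC(=O)C[C@@H]1COC(C)(C)O1 | starting material
25 | lithium enolate of 24 | [Li+].COC([O-])=C[C@@H]1COC(C)(C)O1 | intermediate (not isolated)
26 | methyl 3-(dimethylamino)-2-[(4R)-2,2-dimethyl-1,3-dioxolan-4-yl]propanoate (both C2 epimers) | COC(=O)C(CN(C)C)[C@@H]1COC(C)(C)O1 | intermediate (not isolated)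
27 | {2-[(4R)-2,2-dimethyl-1,3-dioxolan-4-yl]-3-methoxy-3-oxopropyl}trimethylammonium iodide | [I-].COC(=O)C(C[N+](C)(C)C)[C@@H]1COC(C)(C)O1 | intermediate (not isolated)
28 | methyl 2-[(4R)-2,2-dimethyl-1,3-dioxolan-4-yl]prop-2-enoate | COC(=O)C(=C)[C@@H]1COC(C)(C)O1 | intermediate
29 | 2-[(4R)-2,2-dimethyl-1,3-dioxolan-4-yl]prop-2-enoic acid | OC(=O)C(=C)[C@@H]1COC(C)(C)O1 | intermediate
30 | (3aR,4S,6E,10E,11aS)-10-(acetoxymethyl)-6-methyl-3-methylidene-2-oxo-2,3,3a,4,5,8,9,11a-octahydrocyclodeca[b]furan-4-yl 2-[(4R)-2,2-dimethyl-1,3-dioxolan-4-yl]prop-2-enoate | C=C1C(=O)O[C@H]2/C=C(/COC(C)=O)CC/C=C(\C)C[C@H](OC(=O)C(=C)[C@@H]3COC(C)(C)O3)[C@@H]12 | intermediate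
31 | (3aR,4S,6E,10E,11aS)-10-(acetoxymethyl)-6-methyl-3-methylidene-2-oxo-2,3,3a,4,5,8,9,11a-octahydrocyclodeca[b]furan-4-yl (3R)-3,4-dihydroxy-2-methylidenebutanoate | C=C1C(=O)O[C@H]2/C=C(/COC(C)=O)CC/C=C(\C)C[C@H](OC(=O)C(=C)[C@@H](O)CO)[C@@H]12 | intermediate
32 | (3aR,4S,7R,10E,11aS)-10-(acetoxymethyl)-7-hydroperoxy-3,6-dimethylidene-2-oxo-2,3,3a,4,5,6,7,8,9,11a-decahydrocyclodeca[b]furan-4-yl (3R)-3,4-dihydroxy-2-methylidenebutanoate (CNP0307408.1) | C=C1C(=O)O[C@H]2/C=C(/COC(C)=O)CC[C@@H](OO)C(=C)C[C@H](OC(=O)C(=C)[C@@H](O)CO)[C@@H]12 | target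

**Totals**
Total step count: 17. Longest linear sequence: 12 steps from (R)-glycidol (steps 1, 2, 3, 7, 8, 9, 10, 11, 12, 15, 16, 17).

**Three steps most likely to fail**

Step 12 (ring closure). The allylindium carries a silyloxy group on the carbon next to the nucleophilic C7, so loss of silyloxide (1,4-elimination to a dienoate) or protonation can compete with the slow ten-membered closure. The facial selectivity with respect to C8 is a model-based prediction, not a precedent. The fallback sets out from 19 and returns at 22. Pd2(dba)3-catalysed borylation of the allylic bromide with B2pin2 gives the pinacol allylboronate acetal F1. The same wet-silica/oxalic acid hydrolysis gives the enal allylboronate F2. Its covalent C–B bond cannot eliminate or be protonated, and a Sc(OTf)3-catalysed intramolecular allylboration at 2 mM in toluene passes through the same closed chair (syn, hence cis lactone) and lactonises to silyl lactone 22. PPTS/MeOH as in step 12 then gives 23.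

Step 17 (hydroperoxide). The ene reaction could give the 10-hydroperoxy-1(2)-ene regioisomer or the C1 epimer, since the conformation of this 4,5-cis, cis-lactone ring is not the one for which precedent exists. The fallback sets out from 23 and returns at 32. Photooxygenation (O2, tetraphenylporphyrin, light) of the free 8-hydroxy lactone, which has a different conformational bias and a hydrogen-bond donor near the alkene, gives the hydroperoxy alcohol F3. 2-Methoxypropene/PPTS at −20 °C caps the hydroperoxide as the peroxyketal F4. DCC/DMAP esterification with 29 gives the ester F5. AcOH/H2O/THF then removes the acetonide and the peroxyketal together to give 32, so the acid-sensitive 1(10),4-diene never meets the hydrolysis.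

Step 9 (Morita–Baylis–Hillman). The amine-catalysed reaction is slow, and over days the α-silyloxy aldehyde may epimerise or the silyl group may migrate. The fallback sets out from 16 and returns at 18. The lithium enolate of methyl 3-(dimethylamino)propanoate (LDA, THF, −78 °C) adds to the aldehyde in minutes to give the amino alcohol F6. Quaternisation with MeI and NaHCO3-promoted β-elimination then unveil the methylidene group of 18.

**Further compounds**
F1 | step 12 | methyl (2E,4S,6E,10E)-10-(acetoxymethyl)-12,12-diethoxy-6-methyl-2-[(4,4,5,5-tetramethyl-1,3,2-dioxaborolan-2-yl)methyl]-4-(triethylsilyloxy)dodeca-2,6,10-trienoate | CCOC(OCC)/C=C(/COC(C)=O)CC/C=C(\C)C[C@H](O[Si](CC)(CC)CC)/C=C(\CB1OC(C)(C)C(C)(C)O1)C(=O)OC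
F2 | step 12 | methyl (2E,4S,6E,10E)-10-(acetoxymethyl)-6-methyl-12-oxo-2-[(4,4,5,5-tetramethyl-1,3,2-dioxaborolan-2-yl)methyl]-4-(triethylsilyloxy)dodeca-2,6,10-trienoate | O=C/C=C(/COC(C)=O)CC/C=C(\C)C[C@H](O[Si](CC)(CC)CC)/C=C(\CB1OC(C)(C)C(C)(C)O1)C(=O)OC
F3 | step 17 | [(3aR,4S,7R,10E,11aS)-7-hydroperoxy-4-hydroxy-3,6-dimethylidene-2-oxo-2,3,3a,4,5,6,7,8,9,11a-decahydrocyclodeca[b]furan-10-yl]methyl acetate | C=C1C(=O)O[C@H]2/C=C(/COC(C)=O)CC[C@@H](OO)C(=C)C[C@H](O)[C@@H]12
F4 | step 17 | [(3aR,4S,7R,10E,11aS)-4-hydroxy-7-[(2-methoxypropan-2-yl)peroxy]-3,6-dimethylidene-2-oxo-2,3,3a,4,5,6,7,8,9,11a-decahydrocyclodeca[b]furan-10-yl]methyl acetate | C=C1C(=O)O[C@H]2/C=C(/COC(C)=O)CC[C@@H](OOC(C)(C)OC)C(=C)C[C@H](O)[C@@H]12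
F5 | step 17 | (3aR,4S,7R,10E,11aS)-10-(acetoxymethyl)-7-[(2-methoxypropan-2-yl)peroxy]-3,6-dimethylidene-2-oxo-2,3,3a,4,5,6,7,8,9,11a-decahydrocyclodeca[b]furan-4-yl 2-[(4R)-2,2-dimethyl-1,3-dioxolan-4-yl]prop-2-enoate | C=C1C(=O)O[C@H]2/C=C(/COC(C)=O)CC[C@@H](OOC(C)(C)OC)C(=C)C[C@H](OC(=O)C(=C)[C@@H]3COC(C)(C)O3)[C@@H]12
F6 | step 9 | methyl (4S,6E,10E)-10-(acetoxymethyl)-2-[(dimethylamino)methyl]-12,12-diethoxy-3-hydroxy-6-methyl-4-(triethylsilyloxy)dodeca-6,10-dienoate | CCOC(OCC)/C=C(/COC(C)=O)CC/C=C(\C)C[C@H](O[Si](CC)(CC)CC)C(O)C(CN(C)C)C(=O)OC
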